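## Retrosynthetic overview

Atom labels: Cq = quaternary C–Me; a1 = ring-A CH(OAc); a5 = ring-fusion CH; a6 = CH(OH); a7 = C(OH) of the lactone; a8 = lactone O–CH; C10 = CH(OAc) of the ten-membered ring; b = lactone CH(Me).

1. The lactone is formed last, by an intramolecular Reformatsky (aldol-type) closure of an a8-O-2-bromopropionate onto the a7 ketone of a 6/10 α-hydroxy ketone.
2. The ten-membered ring comes from RCM of a vinyl carbinol and a homoprenyl terminus (the cis ring alkene is favoured in a 10-ring). The vinyl carbinol comes from NHK vinylation of an α-keto aldehyde, and the a6–a7–a8 unit from an NHC crossed benzoin of a ring-A aldehyde with glyoxal acetal.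
3. Ring A comes from an organocatalytic Michael/Robinson aldol of methyl 2-methylacetoacetate with an acetal-bearing α-methyl enal, followed by deconjugation and CBS reduction. The C10 carbinol comes from a Weinreb ketone and a syn-selective 1,3-reduction.
4. Ring order: ring A (Steps 2–3), then the 10-membered ring (Step 13), then the lactone (Step 15).

Assumption: 2-bromopropionyl bromide is used as the racemate, since its stereocentre is erased at the zinc enolate. Catalyst enantiomers are chosen to give the drawn absolute configuration. The ring alkene is (Z) by CIP (cis ring bonds), exactly as in the given SMILES.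

## Route

**Step 1**
Reactants: 1 (2,2-dimethoxyacetaldehyde); 2 ((1-formylethylidene)triphenylphosphorane)
Product: 3 ((E)-4,4-dimethoxy-2-methylbut-2-enal)
Conditions: CH2Cl2, 23 °C, 12 h
Reagents that add atoms: none
Why: Stabilized-ylide Wittig olefination gives the (E)-α-methyl enal needed as the iminium acceptor in Step 2.

**Step 2**
Reactants: 3; 4 (methyl 2-methyl-3-oxobutanoate)
Product: 5 (cyclohexenone; Cq and a5 set, a4 epimeric)
Conditions: diphenylprolinol TMS ether (20 mol%, the enantiomer that gives 5), 2-fluorobenzoic acid (20 mol%), toluene, 23 °C, 72 h; then pyrrolidine (0.3 equiv), AcOH, 50 °C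
Reagents that add atoms: none (H2O is lost)
Why: Proposed new method: the prolinol ether forms an iminium with the α,β-disubstituted enal 3 and shields one face, so the enol of 4 adds at the β-carbon (a5). This creates the adjacent quaternary/tertiary pair Cq/a5, and the product is favoured as the trans-diequatorial isomer (CO2Me and CH(OMe)2 trans). The amine/AcOH then closes ring A by intramolecular aldol condensation of the acetyl CH3 onto the aldehyde (Robinson-type). The closest known reactions are organocatalytic iminium Michael additions of α-substituted β-ketoesters to enals and the Robinson/Hajos–Parrish annulation, which have not been combined for an acyclic α-methyl donor and an α,β-disubstituted enal.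

**Step 3**
Reactants: 5
Product: 6 (β,γ-enone, a3=a4)
Conditions: KHMDS (1.1 equiv), THF, −78 °C, 30 min; then AcOH, −78 °C
Reagents that add atoms: none
Why: The α′-position is blocked by Cq, so γ-deprotonation at a4 gives the extended dienolate, and kinetic α-protonation (deconjugation) places the trisubstituted alkene at a3=a4 and erases the a4 stereocentre.

**Step 4**
Reactants: 6
Product: 7 (hydroxy ester, a1 = S)
Conditions: (R)-Me-CBS (20 mol%), catecholborane (1.5 equiv), toluene, −78 °C
Reagents that add atoms: none
Why: CBS reduction is reagent-controlled, differentiating the large quaternary Cq side from the small CH2 (a2) side. It delivers hydride to the face syn to the angular methyl, opposite to the substrate's intrinsic bias, which gives the axial (S)-a1 alcohol; the ester and acetal are untouched.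

**Step 5**
Reactants: 7
Product: 8 (Weinreb amide)
Conditions: MeONHMe·HCl (3 equiv), i-PrMgCl (6 equiv), THF, −20 → 0 °C
Reagents that add atoms: N,O-dimethylhydroxylamine hydrochloride, CNOC.Cl
Why: Magnesium amide exchange (Williams Weinreb amidation) converts the hindered methyl ester into an amide that stops at the ketone stage in Step 6.

**Step 6**
Reactants: 8; 9 (4-bromo-2-methylbut-1-ene, converted in situ to the Grignard with Mg)
Product: 10 (β-hydroxy ketone)
Conditions: 3-methylbut-3-en-1-ylMgBr (3 equiv), THF, 0 → 23 °C
Reagents that add atoms: none (the C5 unit comes from 9)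
Why: Grignard addition to a Weinreb amide stops cleanly at the ketone, and the free a1-alkoxide is tolerated with the excess reagent.

**Step 7**
Reactants: 10
Product: 11 (1,3-syn diol)
Conditions: Et2BOMe (1.2 equiv), NaBH4 (1.5 equiv), THF/MeOH 4:1, −78 °C; then H2O2, aq. NaHCO3
Reagents that add atoms: none
Why: Narasaka–Prasad reduction proceeds through a six-membered boron chelate of the β-hydroxy ketone and delivers hydride axially, giving the syn-1,3-diol with the C10 configuration of the target relative to a1.

**Step 8**
Reactants: 11
Product: 12 (a1,C10-diacetate)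
Conditions: Ac2O (10 equiv), DMAP (0.3 equiv), Et3N, CH2Cl2, 40 °C
Reagents that add atoms: acetic anhydride, CC(=O)OC(C)=O
Why: Exhaustive acylation installs both target acetates early, where they survive every later step.

**Step 9**
Reactants: 12
Product: 13 (a6 aldehyde)
Conditions: Ce(OTf)3 (10 mol%), wet MeNO2, 23 °C
Reagents that add atoms: water, O
Why: Near-neutral Lewis-acid acetal hydrolysis leaves the acetates and the 1,1-disubstituted alkene intact, and the α-stereocentre a5 remains in its stable trans-diequatorial arrangement.

**Step 10**
Reactants: 13; 1 (3 equiv, added slowly)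
Product: 14 (α-hydroxy ketone; a6 set, a7 ketone, a8 dimethyl acetal)
Conditions: aminoindanol-derived chiral triazolium salt (20 mol%), i-Pr2NEt (20 mol%), THF, 0 → 23 °C
Reagents that add atoms: none (the glyoxal acetal is a numbered reactant)
Why: Proposed new method: the chiral NHC adds to glyoxal acetal 1 to give an acetal-bearing Breslow intermediate (acyl anion), which attacks one face of the hindered aldehyde 13 and sets a6; collapse releases a7 at the ketone level with a8 as a masked aldehyde. The closest known reaction is the NHC-catalysed crossed benzoin/acyloin reaction with α-oxygenated aldehyde donors, not yet shown for a glyoxal acetal donor and an α-branched, β-quaternary aliphatic acceptor.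

**Step 11**
Reactants: 14
Product: 15 (α-keto aldehyde)
Conditions: TFA/H2O/CH2Cl2 (1:1:20), 0 → 23 °C
Reagents that add atoms: water, O
Why: Acid hydrolysis of the α-keto dimethyl acetal frees the a8 aldehyde; the acetates survive.

**Step 12**
Reactants: 15; 16 (vinyl bromide, 1 M in THF)
Product: 17 (a8 vinyl carbinol)
Conditions: CrCl2 (8 equiv), NiCl2 (0.1 equiv), DMF, 23 °C
Reagents that add atoms: none (the vinyl group comes from 16)
Why: Nozaki–Hiyama–Kishi vinylation is chemoselective for the aldehyde over the a7 ketone, free OH and acetates; the a8 configuration arises from chelation-controlled addition to the α-keto aldehyde (assumed, with a Mitsunobu inversion option in Step 14).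

**Step 13**
Reactants: 17
Product: 18 (6/10 bicyclic α-hydroxy ketone, Z ring alkene)
Conditions: Hoveyda–Grubbs II (20 mol%), Ti(OiPr)4 (0.3 equiv), toluene (0.002 M), 80 °C, slow addition
Reagents that add atoms: none (ethylene is lost)
Why: Ring-closing metathesis of the vinyl carbinol with the methallyl-type terminal alkene forms the trisubstituted a9=a10 bond, and ring strain in a ten-membered ring demands the cis (Z) alkene shown in the target.

**Step 14**
Reactants: 18; 19 (2-bromopropionyl bromide)
Product: 20 (a8 2-bromopropionate)
Conditions: pyridine, CH2Cl2, −40 → 0 °C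
Reagents that add atoms: none (the acyl unit comes from 19)
Why: The less hindered allylic a8-OH is acylated selectively over the a6-OH, which is neopentyl-like and sits next to the ring.

**Step 15**
Reactants: 20
Product: 21 (target)
Conditions: Zn dust, TMSCl (cat.), THF, 50 °C, 0.005 M
Reagents that add atoms: none
Why: An intramolecular Reformatsky (aldol-type) reaction: the tethered zinc enolate adds to the a7 ketone in a five-membered closure (chosen over SmI2, which would cleave the α-acyloxy ketone). The macrocycle conformation, with zinc chelated between the a6 oxygen and the a7 carbonyl, directs formation of the trans-fused lactone, the tertiary a7-OH and the b-methyl stereocentre, and the a6-OH is left free as in the target.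

## Compound list

| No. | Name | SMILES | Role |
|---|---|---|---|
| 1 | 2,2-dimethoxyacetaldehyde | COC(OC)C=O | starting material |
| 2 | (1-formylethylidene)triphenylphosphorane | CC(C=O)=P(c1ccccc1)(c1ccccc1)c1ccccc1 | starting material |
| 3 | (E)-4,4-dimethoxy-2-methylbut-2-enal | O=C/C(C)=C/C(OC)OC | intermediate |
| 4 | methyl 2-methyl-3-oxobutanoate | CC(=O)C(C)C(=O)OC | starting material |
| 5 | methyl 6-(dimethoxymethyl)-1,5-dimethyl-2-oxocyclohex-3-ene-1-carboxylate (C5 epimeric) | O=C1C=CC(C)[C@H](C(OC)OC)[C@@]1(C)C(=O)OC | intermediate |
| 6 | methyl 6-(dimethoxymethyl)-1,5-dimethyl-2-oxocyclohex-4-ene-1-carboxylate | O=C1CC=C(C)[C@H](C(OC)OC)[C@@]1(C)C(=O)OC | intermediate |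
| 7 | methyl 6-(dimethoxymethyl)-2-hydroxy-1,5-dimethylcyclohex-4-ene-1-carboxylate | O[C@H]1CC=C(C)[C@H](C(OC)OC)[C@@]1(C)C(=O)OC | intermediate |
| 8 | Weinreb amide of 7 | O[C@H]1CC=C(C)[C@H](C(OC)OC)[C@@]1(C)C(=O)N(C)OC | intermediate |
| 9 | 4-bromo-2-methylbut-1-ene | C=C(C)CCBr | starting material |
| 10 | β-hydroxy ketone (4-methylpent-4-en-1-one on the ring) | O[C@H]1CC=C(C)[C@H](C(OC)OC)[C@@]1(C)C(=O)CCC(C)=C | intermediate |
| 11 | 1,3-syn diol | O[C@H]1CC=C(C)[C@H](C(OC)OC)[C@@]1(C)[C@H](O)CCC(C)=C | intermediate |
| 12 | diacetate of 11 | CC(=O)O[C@H]1CC=C(C)[C@H](C(OC)OC)[C@@]1(C)[C@H](OC(C)=O)CCC(C)=C | intermediate |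
| 13 | diacetate a6 aldehyde | CC(=O)O[C@H]1CC=C(C)[C@H](C=O)[C@@]1(C)[C@H](OC(C)=O)CCC(C)=C | intermediate |
| 14 | α-hydroxy ketone acetal | CC(=O)O[C@H]1CC=C(C)[C@H]([C@@H](O)C(=O)C(OC)OC)[C@@]1(C)[C@H](OC(C)=O)CCC(C)=C | intermediate |
| 15 | α-keto aldehyde | CC(=O)O[C@H]1CC=C(C)[C@H]([C@@H](O)C(=O)C=O)[C@@]1(C)[C@H](OC(C)=O)CCC(C)=C | intermediate |
| 16 | vinyl bromide | C=CBr | starting material |
| 17 | a8 vinyl carbinol (diene) | CC(=O)O[C@H]1CC=C(C)[C@H]([C@@H](O)C(=O)[C@@H](O)C=C)[C@@]1(C)[C@H](OC(C)=O)CCC(C)=C | intermediate |
| 18 | 6/10 bicyclic α-hydroxy ketone diacetate (Z ring alkene) | CC(=O)O[C@H]1CC=C(C)[C@@H]2[C@@H](O)C(=O)[C@@H](O)/C=C(/C)CC[C@@H](OC(C)=O)[C@@]12C | intermediate |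
| 19 | 2-bromopropionyl bromide (racemic) | CC(Br)C(=O)Br | starting material |
| 20 | a8 2-bromopropionate of 18 | CC(=O)O[C@H]1CC=C(C)[C@@H]2[C@@H](O)C(=O)[C@@H](OC(=O)C(C)Br)/C=C(/C)CC[C@@H](OC(C)=O)[C@@]12C | intermediate |
| 21 | target | CC(=O)O[C@H]1CC=C(C)[C@@H]2[C@@H](O)[C@@]3(O)[C@H](/C=C(/C)CC[C@@H](OC(C)=O)[C@@]12C)OC(=O)[C@@H]3C | target |

## Totals

Total steps: 15. Longest linear sequence: 15.

## Three steps most likely to fail

1. **Step 2 (proposed new).** A tertiary acyclic donor adding to an α,β-disubstituted iminium may be slow, and it may give poor dr or ee at Cq/a5.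
   Fallback (known chemistry): change the source of stereocontrol. Run the Michael/aldol annulation with the 8-phenylmenthyl ester of 4 under achiral pyrrolidine/AcOH, so that the auxiliary directs the addition. The auxiliary is removed in Step 5 when the Weinreb amide forms.

2. **Step 10 (proposed new).** The hindered aldehyde may not be a competent crossed-benzoin acceptor, and the donor may homo-couple.
   Fallback (known chemistry): add 1-ethoxyvinyllithium to 13, hydrolyse the enol ether to the methyl ketone, then carry out a SeO2 (Riley) oxidation to give 15 directly. The a6 configuration would then rely on Felkin–Anh control, with oxidation/reduction to correct it if needed.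

3. **Step 13.** RCM to a trisubstituted ten-membered alkene next to an α-hydroxy ketone may fail through Ru chelation or oligomerisation.
   Fallback (known chemistry): use a different macrocyclization. In Step 6, replace 9 with the ketal Grignard of 4-bromobutan-2-one to give a methyl-ketone side chain. Convert it to the (Z)-vinyl bromide by CBr4/PPh3, then Pd/Bu3SnH Z-selective hydrodebromination. Close the ring by intramolecular NHK onto the a8 aldehyde, with the a8 aldehyde present instead of the vinyl carbinol.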